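The bicyclo[3.1.1]heptenone core is traced back to a longibornane: the cyclobutane carbon C5 is returned from C10 to the methyl-bearing C9, so that the cyclohexenone ring C5–C6–C7(=O)–C8=C9–C10 becomes the cyclopentanone ring of a norbornanone carrying an endo iodide at C10. In the key step the C7 enolate pushes the C9–C5 bond, which lies anti to the C10–I bond, onto C10: a single 1,2-shift enlarges the ketone ring to the enone ring, contracts the neighbouring five-membered ring to the cyclobutane and fixes C10. The precursor, a tricyclic keto iodide that looks like a bornane, comes from an intramolecular double Michael addition of a cyclopentenone bearing an enoate side chain.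

Key step: step 12

Atom labels (kept through all intermediates): C1 = carbinol carbon that ends as the angelate; C2 = CH2; C3 = carbinol carbon that ends as the epoxy ester; C4 = CMe2; C5 = cyclobutane CH next to C4; C6 = cyclobutane CH next to the ketone; C7 = C=O; C8 = enone CH; C9 = enone C–CH3; C10 = cyclobutane CH next to C9; C11 = quaternary cyclobutane carbon (CH3 and C1). In the tricyclic intermediates 20–24, "endo" means on the side of the C7–C8 bridge and "exo" on the side of the one-carbon bridge C5.

Assumption: (−)-Ipc2BCl is taken as the antipode whose methyl ketone enolate attacks the Re face of aldehyde 9 (3R carbinol); if the opposite sense is found, (+)-Ipc2BCl is used and nothing else changes.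

Step 1
Reactants: 1 (R)-4-(tert-butyldimethylsilyloxy)cyclopent-2-en-1-one; 2 1-methoxy-2-methyl-1-(trimethylsilyloxy)prop-1-ene
Product: 5 methyl 2-methyl-2-[(1R)-4-oxocyclopent-2-en-1-yl]propanoate, via TMS enol ether adduct 3 (not isolated), via trans silyloxy ketone 4 (not isolated)
Conditions: TMSOTf (10 mol%), CH2Cl2, −78 °C; 1 M HCl; then DBU, CH2Cl2, 0 °C
Reagents that add atoms: none
Why: Mukaiyama–Michael addition of the ketene silyl acetal should occur anti to the silyloxy group, and E1cB loss of silanolate then moves the enone, so that the new stereocenter C5 (R) is set by the stereocenter of 1, which is itself erased.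

Step 2
Reactants: 5 methyl 2-methyl-2-[(1R)-4-oxocyclopent-2-en-1-yl]propanoate
Product: 7 methyl 2-methyl-2-[(1R)-2-methyl-4-oxocyclopent-2-en-1-yl]propanoate, via TMS enol ether 6 (not isolated)
Conditions: Me2CuLi, TMSCl, THF, −78 °C; then Pd(OAc)2 (10 mol%), O2 (1 atm), DMSO, 23 °C
Reagents that add atoms: Me2CuLi, [Li+].C[Cu-]C
Why: Conjugate addition of the Gilman reagent trans to the tert-alkyl group gives a regiodefined silyl enol ether whose Saegusa oxidation re-forms the enone on the methyl side only, the transient methyl-bearing stereocenter becoming trigonal.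

Step 3
Reactants: 7 methyl 2-methyl-2-[(1R)-2-methyl-4-oxocyclopent-2-en-1-yl]propanoate
Product: 8 (4R)-4-(1-hydroxy-2-methylpropan-2-yl)-3-methylcyclopent-2-en-1-ol (both carbinol epimers)
Conditions: i-Bu2AlH (4.5 equiv), CH2Cl2, −78 → 0 °C; Rochelle salt work-up
Reagents that add atoms: none
Why: Hydride reduction of the ester to the primary alcohol and 1,2-reduction of the enone, the new carbinol centre being of no consequence because it is oxidized again.

Step 4
Reactants: 8 (4R)-4-(1-hydroxy-2-methylpropan-2-yl)-3-methylcyclopent-2-en-1-ol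
Product: 9 2-methyl-2-[(1R)-2-methyl-4-oxocyclopent-2-en-1-yl]propanal
Conditions: Dess–Martin periodinane (2.5 equiv), CH2Cl2, 23 °C
Reagents that add atoms: none
Why: Dess–Martin oxidation returns the enone and gives the non-enolizable neopentyl aldehyde without touching C5.

Step 5
Reactants: 10 butane-2,3-dione (3 equiv); 11 benzyl (triphenylphosphoranylidene)acetate
Product: 12 benzyl (2E)-3-methyl-4-oxopent-2-enoate
Conditions: CH2Cl2, 23 °C
Reagents that add atoms: none
Why: Wittig olefination of one carbonyl of the 1,2-diketone by the stabilized ylide should give the E enoate with the acetyl group trans to the ester.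

Step 6
Reactants: 12 benzyl (2E)-3-methyl-4-oxopent-2-enoate; 9 2-methyl-2-[(1R)-2-methyl-4-oxocyclopent-2-en-1-yl]propanal
Product: 14 benzyl (2E,6R)-6-hydroxy-3,7-dimethyl-7-[(1R)-2-methyl-4-oxocyclopent-2-en-1-yl]-4-oxooct-2-enoate, via boron enolate 13 (not isolated)
Conditions: (−)-Ipc2BCl, Et3N, Et2O, 0 °C; then 9, −78 → −20 °C; pH 7 buffer, MeOH
Reagents that add atoms: none
Why: Reagent-controlled boron aldol reaction of the methyl ketone, in which the isopinocampheyl groups select the aldehyde face and set C3 (R), while the boron enolate adds to the aldehyde and not to the ring enone.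

Step 7
Reactants: 14 benzyl (2E,6R)-6-hydroxy-3,7-dimethyl-7-[(1R)-2-methyl-4-oxocyclopent-2-en-1-yl]-4-oxooct-2-enoate
Product: 15 benzyl (2E,4R,6R)-4,6-dihydroxy-3,7-dimethyl-7-[(1R)-2-methyl-4-oxocyclopent-2-en-1-yl]oct-2-enoate
Conditions: Me4NBH(OAc)3, AcOH/MeCN, −30 °C
Reagents that add atoms: none
Why: Evans–Saksena reduction, in which the C3 hydroxyl binds the triacetoxyborohydride and delivers hydride intramolecularly to set C1 (R) anti to C3, the unchelated ring enone being left alone.

Step 8
Reactants: 15 benzyl (2E,4R,6R)-4,6-dihydroxy-3,7-dimethyl-7-[(1R)-2-methyl-4-oxocyclopent-2-en-1-yl]oct-2-enoate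
Product: 17 bis-silyl ether of 15 (TBS on the C1 oxygen; TES on the C3 oxygen), via mono-TBS ether 16 (not isolated)
Conditions: TBSCl (1.1 equiv), imidazole, CH2Cl2, 0 → 23 °C; then 2,6-lutidine, TESOTf, −78 → 0 °C
Reagents that add atoms: TBSCl, CC(C)(C)[Si](C)(C)Cl; TESOTf, CC[Si](CC)(CC)OS(=O)(=O)C(F)(F)F
Why: Silyl ether formation in which the silyl chloride should react only with the less hindered allylic C1 hydroxyl, so that the neopentyl C3 hydroxyl is left for the silyl triflate and the two oxygens become distinguishable.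

Step 9
Reactants: 17 bis-silyl ether (cyclopentenone with enoate side chain)
Product: 21 tricyclic keto benzyl ester (norbornanone with bridgeheads C6 and C9; CO2Bn endo on C10), via lithium dienolate 18 (not isolated), via lithium ester enolate 19 (not isolated), via lithium ketone enolate 20 (not isolated)
Conditions: LiN(SiMe3)2 (1.2 equiv), THF, −78 → 23 °C; aq. NH4Cl
Reagents that add atoms: none
Why: Intramolecular double Michael addition (anionic formal Diels–Alder reaction), in which the kinetic α′-enolate adds to the enoate β-carbon C11 on the ring face that carries the tether (fixed by C5) and the ester enolate closes onto the enone β-carbon C9, which sets C6, C9 and C11 and places the ester on the less hindered endo side.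

Step 10
Reactants: 21 tricyclic keto benzyl ester
Product: 22 tricyclic keto acid (CO2H endo on C10)
Conditions: H2 (1 atm), Pd/C (10%), EtOAc, 23 °C
Reagents that add atoms: none
Why: Hydrogenolysis of the benzyl ester leaves the silyl ethers, the ketone and all stereocenters untouched.

Step 11
Reactants: 22 tricyclic keto acid
Product: 23 tricyclic keto iodide (iodine endo on C10)
Conditions: PhI(OAc)2, I2, cyclohexane, hν (tungsten lamp), 40 °C
Reagents that add atoms: I2, II
Why: Hunsdiecker-type decarboxylative iodination through the acyl hypoiodite, in which the secondary C10 radical should take iodine from the endo face because the exo face is covered by the gem-dimethyl carbon C4 of the seven-membered ring.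

Step 12
Reactants: 23 tricyclic keto iodide
Product: 25 bis-silyl ether of the target diol core (bicyclo[3.1.1]hept-3-en-2-one with bridging seven-membered ring), via potassium enolate 24 (not isolated)
Conditions: KN(SiMe3)2 (1.1 equiv), THF, −78 → 45 °C, dark
Reagents that add atoms: none
Why: Proposed new method: the potassium enolate of the C7 ketone (C7=C8) is aligned with the C9–C5 σ bond, and this bond is anti-periplanar to the endo C10–I bond, so that electron push from the enolate and loss of iodide should move C5 from C9 to C10 in one concerted 1,2-shift while the C8=C9 double bond forms. The closest known reactions are the semipinacol rearrangement of 2-sulfonyloxy or 2-halo alkoxides and the base-induced Wagner–Meerwein shift–elimination of bridged keto sulfonates; here the enolate carbon takes the part of the alkoxide oxygen (a vinylogous semipinacol), and the shift is the reverse of the acid-driven pinane-to-bornane rearrangement, paid for by iodide loss and enone formation. No ring is closed by cyclization: the cyclopentanone ring C5–C6–C7–C8–C9 is enlarged to the cyclohexenone ring by insertion of C10 through the 1,2-alkyl shift, and the second five-membered ring C5–C6–C11–C10–C9 is contracted to the cyclobutane. C10 is the only new stereocenter and is set by inversion (C5 enters anti to iodide), C5 migrates with retention and C9 becomes trigonal. The step needs migration of C5 in preference to C8 and to cyclopropane formation by attack of C8 on C10: the endo iodide places only the C9–C5 bond anti to it and rules out backside attack by C8, and C9 and C11 are quaternary, so that neither β-elimination nor substitution can compete.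

Step 13
Reactants: 25 bis-silyl ether of the diol core
Product: 26 C3 alcohol (TBS ether kept on the C1 oxygen)
Conditions: HF·pyridine, pyridine, THF, 0 °C
Reagents that add atoms: none
Why: Selective desilylation that distinguishes the labile triethylsilyl ether from the tert-butyldimethylsilyl ether, no stereocenter being involved.

Step 14
Reactants: 27 (2E)-2-methylbut-2-en-1-ol
Product: 28 [(2R,3R)-2,3-dimethyloxiran-2-yl]methanol
Conditions: Ti(OiPr)4, D-(−)-diisopropyl tartrate, t-BuOOH, 4 Å molecular sieves, CH2Cl2, −20 °C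
Reagents that add atoms: t-BuOOH, CC(C)(C)OO
Why: Sharpless asymmetric epoxidation, in which the D-(−)-tartrate should deliver oxygen to the face of the E allylic alcohol that gives the (2R,3R) epoxy alcohol.

Step 15
Reactants: 28 [(2R,3R)-2,3-dimethyloxiran-2-yl]methanol
Product: 29 (2S,3R)-2,3-dimethyloxirane-2-carboxylic acid
Conditions: RuCl3 (cat.), NaIO4, CCl4/MeCN/H2O, 23 °C
Reagents that add atoms: water, O; NaIO4, [Na+].[O-]I(=O)(=O)=O
Why: RuO4 oxidation of the primary alcohol to the acid without opening of the epoxide, the stereocenters being untouched (only the descriptor of C2 changes).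

Step 16
Reactants: 26 C3 alcohol; 29 (2S,3R)-2,3-dimethyloxirane-2-carboxylic acid
Product: 31 C3 epoxy ester (TBS ether on the C1 oxygen), via mixed anhydride 30 (not isolated)
Conditions: 29, 2,4,6-trichlorobenzoyl chloride, Et3N, THF, 23 °C; then 26, DMAP, toluene, 60 °C
Reagents that add atoms: none
Why: Yamaguchi esterification, in which DMAP should transfer the aliphatic acyl group of the mixed anhydride to the hindered C3 hydroxyl with no change at any stereocenter.

Step 17
Reactants: 31 C3 epoxy ester (TBS ether on the C1 oxygen)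
Product: 32 C1 alcohol bearing the C3 epoxy ester
Conditions: HF·pyridine, pyridine, THF, 23 °C
Reagents that add atoms: none
Why: Fluoride-mediated cleavage of the remaining silyl ether under buffered conditions that the epoxy ester and the enone should tolerate.

Step 18
Reactants: 32 C1 alcohol bearing the C3 epoxy ester; 33 angelic acid
Product: 35 CNP0149458.1 (target), via mixed anhydride 34 (not isolated)
Conditions: 33, 2,4,6-trichlorobenzoyl chloride, Et3N, toluene, 23 °C; then 32, 80 °C
Reagents that add atoms: none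
Why: Yamaguchi-type acylation with the preformed mixed anhydride of angelic acid in toluene without nucleophilic catalyst, conditions chosen to keep the Z geometry of the acyl group.

Compound list
1 | (R)-4-(tert-butyldimethylsilyloxy)cyclopent-2-en-1-one | O=C1C=C[C@H](O[Si](C)(C)C(C)(C)C)C1 | starting material
2 | 1-methoxy-2-methyl-1-(trimethylsilyloxy)prop-1-ene (TMS ketene acetal of methyl isobutyrate) | COC(O[Si](C)(C)C)=C(C)C | starting material
3 | TMS enol ether of the trans Michael adduct (ring C7(OTMS)=C6, C5 bearing CMe2CO2Me, C9 bearing OTBS) | C[Si](C)(C)OC1=C[C@@H](C(C)(C)C(=O)OC)[C@H](O[Si](C)(C)C(C)(C)C)C1 | intermediate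
4 | methyl 2-[(1S,2R)-2-(tert-butyldimethylsilyloxy)-4-oxocyclopentyl]-2-methylpropanoate (trans) | O=C1C[C@@H](C(C)(C)C(=O)OC)[C@H](O[Si](C)(C)C(C)(C)C)C1 | intermediate
5 | methyl 2-methyl-2-[(1R)-4-oxocyclopent-2-en-1-yl]propanoate | O=C1C=C[C@H](C(C)(C)C(=O)OC)C1 | intermediate
6 | TMS enol ether of the trans 3-methyl-4-substituted cyclopentanone (C7(OTMS)=C8) | C[Si](C)(C)OC1=C[C@@H](C)[C@H](C(C)(C)C(=O)OC)C1 | intermediate
7 | methyl 2-methyl-2-[(1R)-2-methyl-4-oxocyclopent-2-en-1-yl]propanoate | O=C1C=C(C)[C@H](C(C)(C)C(=O)OC)C1 | intermediate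
8 | (4R)-4-(1-hydroxy-2-methylpropan-2-yl)-3-methylcyclopent-2-en-1-ol, both carbinol epimers | OC1C=C(C)[C@H](C(C)(C)CO)C1 | intermediate
9 | 2-methyl-2-[(1R)-2-methyl-4-oxocyclopent-2-en-1-yl]propanal | O=C1C=C(C)[C@H](C(C)(C)C=O)C1 | intermediate
10 | butane-2,3-dione | CC(=O)C(C)=O | starting material
11 | benzyl (triphenylphosphoranylidene)acetate | O=C(OCc1ccccc1)C=P(c1ccccc1)(c1ccccc1)c1ccccc1 | starting material
12 | benzyl (2E)-3-methyl-4-oxopent-2-enoate | CC(=O)/C(C)=C/C(=O)OCc1ccccc1 | intermediate
13 | diisopinocampheylboron enolate of 12 (boryloxy diene) | C=C(OB([C@@H]1C[C@@H]2C[C@H]([C@H]1C)C2(C)C)[C@@H]1C[C@@H]2C[C@H]([C@H]1C)C2(C)C)/C(C)=C/C(=O)OCc1ccccc1 | intermediate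
14 | benzyl (2E,6R)-6-hydroxy-3,7-dimethyl-7-[(1R)-2-methyl-4-oxocyclopent-2-en-1-yl]-4-oxooct-2-enoate | O=C(OCc1ccccc1)/C=C(\C)C(=O)C[C@@H](O)C(C)(C)[C@@H]1CC(=O)C=C1C | intermediate
15 | benzyl (2E,4R,6R)-4,6-dihydroxy-3,7-dimethyl-7-[(1R)-2-methyl-4-oxocyclopent-2-en-1-yl]oct-2-enoate (anti diol) | O=C(OCc1ccccc1)/C=C(\C)[C@H](O)C[C@@H](O)C(C)(C)[C@@H]1CC(=O)C=C1C | intermediate
16 | 4-O-TBS ether of 15 (silyl on the C1 oxygen) | O=C(OCc1ccccc1)/C=C(\C)[C@H](O[Si](C)(C)C(C)(C)C)C[C@@H](O)C(C)(C)[C@@H]1CC(=O)C=C1C | intermediate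
17 | 4-O-TBS-6-O-TES bis-silyl ether of 15 | O=C(OCc1ccccc1)/C=C(\C)[C@H](O[Si](C)(C)C(C)(C)C)C[C@@H](O[Si](CC)(CC)CC)C(C)(C)[C@@H]1CC(=O)C=C1C | intermediate
18 | lithium cross-conjugated dienolate of 17 (C6=C7(OLi)) | [Li+].O=C(OCc1ccccc1)/C=C(\C)[C@H](O[Si](C)(C)C(C)(C)C)C[C@@H](O[Si](CC)(CC)CC)C(C)(C)[C@@H]1C=C([O-])C=C1C | intermediate
19 | lithium ester enolate after the first Michael addition (cyclopentenone fused to the seven-membered ring; C6–C11 bond formed) | [Li+].CC(C)(C)[Si](C)(C)O[C@@H]1C[C@@H](O[Si](CC)(CC)CC)C(C)(C)[C@@H]2[C@@H](C(=O)C=C2C)[C@@]1(C)C=C([O-])OCc1ccccc1 | intermediate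
20 | lithium C7=C8 enolate of 21 | [Li+].CC(C)(C)[Si](C)(C)O[C@@H]1C[C@@H](O[Si](CC)(CC)CC)C(C)(C)[C@@H]2[C@H]3C([O-])=C[C@]2(C)[C@H](C(=O)OCc4ccccc4)[C@]31C | intermediate
21 | tricyclic keto benzyl ester: norbornan-2-one (bridgeheads C6 and C9, one-carbon bridge C5, bridges C7(=O)–C8 and C10–C11) fused to the seven-membered ring C5–C4–C3–C2–C1–C11–C6; CH3 on C9, CH3 endo on C11, CO2Bn endo on C10, (1R)-OTBS, (3R)-OTES | CC(C)(C)[Si](C)(C)O[C@@H]1C[C@@H](O[Si](CC)(CC)CC)C(C)(C)[C@@H]2[C@H]3C(=O)C[C@]2(C)[C@H](C(=O)OCc4ccccc4)[C@]31C | intermediate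
22 | tricyclic keto acid (as 21, CO2H endo on C10) | CC(C)(C)[Si](C)(C)O[C@@H]1C[C@@H](O[Si](CC)(CC)CC)C(C)(C)[C@@H]2[C@H]3C(=O)C[C@]2(C)[C@H](C(=O)O)[C@]31C | intermediate
23 | tricyclic keto iodide (as 21, iodine endo on C10, anti to the C9–C5 bond) | CC(C)(C)[Si](C)(C)O[C@@H]1C[C@@H](O[Si](CC)(CC)CC)C(C)(C)[C@@H]2[C@H]3C(=O)C[C@]2(C)[C@H](I)[C@]31C | intermediate
24 | potassium C7=C8 enolate of 23 | [K+].CC(C)(C)[Si](C)(C)O[C@@H]1C[C@@H](O[Si](CC)(CC)CC)C(C)(C)[C@@H]2[C@H]3C([O-])=C[C@]2(C)[C@H](I)[C@]31C | intermediate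
25 | target diol core as 1-O-TBS-3-O-TES ether (1R,3R,5S,6R,10R,11R in the atom labels above) | CC(C)(C)[Si](C)(C)O[C@@H]1C[C@@H](O[Si](CC)(CC)CC)C(C)(C)[C@@H]2[C@H]3C(=O)C=C(C)[C@@H]2[C@]31C | intermediate
26 | C3 alcohol of the core (1-O-TBS) | CC(C)(C)[Si](C)(C)O[C@@H]1C[C@@H](O)C(C)(C)[C@@H]2[C@H]3C(=O)C=C(C)[C@@H]2[C@]31C | intermediate
27 | (2E)-2-methylbut-2-en-1-ol (tiglyl alcohol) | C/C=C(\C)CO | starting material
28 | [(2R,3R)-2,3-dimethyloxiran-2-yl]methanol | OC[C@@]1(C)O[C@@H]1C | intermediate
29 | (2S,3R)-2,3-dimethyloxirane-2-carboxylic acid | OC(=O)[C@@]1(C)O[C@@H]1C | intermediate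
30 | mixed anhydride of 29 with 2,4,6-trichlorobenzoic acid | O=C(OC(=O)c1c(Cl)cc(Cl)cc1Cl)[C@@]1(C)O[C@@H]1C | intermediate
31 | core with the (2S,3R)-epoxy ester on the C3 oxygen and TBS on the C1 oxygen | CC(C)(C)[Si](C)(C)O[C@@H]1C[C@@H](OC(=O)[C@@]2(C)O[C@@H]2C)C(C)(C)[C@@H]2[C@H]3C(=O)C=C(C)[C@@H]2[C@]31C | intermediate
32 | core with the epoxy ester on the C3 oxygen and free C1 hydroxyl | O[C@@H]1C[C@@H](OC(=O)[C@@]2(C)O[C@@H]2C)C(C)(C)[C@@H]2[C@H]3C(=O)C=C(C)[C@@H]2[C@]31C | intermediate
33 | angelic acid, (2Z)-2-methylbut-2-enoic acid | C/C=C(/C)C(=O)O | starting material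
34 | mixed anhydride of angelic acid with 2,4,6-trichlorobenzoic acid | C/C=C(/C)C(=O)OC(=O)c1c(Cl)cc(Cl)cc1Cl | intermediate
35 | CNP0149458.1: core with the angelate on the C1 oxygen and the (2S,3R)-2,3-dimethyloxirane-2-carboxylate on the C3 oxygen | C/C=C(/C)C(=O)O[C@@H]1C[C@@H](OC(=O)[C@@]2(C)O[C@@H]2C)C(C)(C)[C@@H]2[C@H]3C(=O)C=C(C)[C@@H]2[C@]31C | target

Total step count: 18
Longest linear sequence: 15 steps (steps 1–4, 6–13 and 16–18)

Steps most likely to fail

Step 12 (enolate-triggered ring expansion). The enolate may fail to engage the C9–C5 bond, through poor overlap or too little driving force, so that the iodide survives or decays by electron transfer. The fallback sets out from acid 22 and comes back at enone 25, which also spares the iodination of step 11. It runs the same skeletal change as a Demjanov-type deaminative rearrangement built from known reactions. Acid 22 is treated with diphenylphosphoryl azide and Et3N to give the acyl azide F1, which on warming in toluene should undergo Curtius rearrangement with retention to the endo isocyanate F2. Hydrolysis with aqueous LiOH in THF gives the endo amine F3. Isoamyl nitrite and AcOH in CHCl3 then give the diazonium acetate F4, in which the C9–C5 bond anti to the leaving nitrogen migrates and the C8 proton next to the ketone is lost, giving 25. This requires the endo acid that step 9 is expected to deliver.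

Step 9 (double Michael addition). γ-Deprotonation and proton exchange, or a first conjugate addition that is too slow at the fully substituted β-carbon C11, may let epimerization at C5 or oligomerization win over ring closure. The fallback sets out from 17 and comes back at 21 and uses the neutral, concerted counterpart. TMSCl, Et3N and ZnCl2 in toluene convert 17 into the cross-conjugated silyl dienol ether F5, which on heating (160 °C, sealed tube) should undergo intramolecular [4+2] cycloaddition to the tricyclic silyl enol ether F6. Dilute HCl on work-up gives 21.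

Step 18 (angeloylation). The Z acyl unit may isomerize to the E (tigloyl) form during the slow acylation of the hindered C1 hydroxyl. The fallback sets out from 32 and comes back at 35 and builds the Z double bond on the molecule instead of transferring it. Alcohol 32 is esterified (DCC, DMAP, CH2Cl2) with 2-[bis(2,2,2-trifluoroethoxy)phosphoryl]propanoic acid to give the phosphonopropionate ester F7. A Still–Gennari olefination (KN(SiMe3)2, 18-crown-6, acetaldehyde, THF, −78 °C) then gives the Z-2-methylbut-2-enoate 35.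

Further compounds
F1 | step 12 | acyl azide (tricyclic keto acyl azide, endo on C10) | CC(C)(C)[Si](C)(C)O[C@@H]1C[C@@H](O[Si](CC)(CC)CC)C(C)(C)[C@@H]2[C@H]3C(=O)C[C@]2(C)[C@H](C(=O)N=[N+]=[N-])[C@]31C
F2 | step 12 | endo isocyanate | CC(C)(C)[Si](C)(C)O[C@@H]1C[C@@H](O[Si](CC)(CC)CC)C(C)(C)[C@@H]2[C@H]3C(=O)C[C@]2(C)[C@H](N=C=O)[C@]31C
F3 | step 12 | endo amine | CC(C)(C)[Si](C)(C)O[C@@H]1C[C@@H](O[Si](CC)(CC)CC)C(C)(C)[C@@H]2[C@H]3C(=O)C[C@]2(C)[C@H](N)[C@]31C
F4 | step 12 | diazonium acetate | CC(C)(C)[Si](C)(C)O[C@@H]1C[C@@H](O[Si](CC)(CC)CC)C(C)(C)[C@@H]2[C@H]3C(=O)C[C@]2(C)[C@H]([N+]#N)[C@]31C.CC(=O)[O-]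
F5 | step 9 | silyl dienol ether (TMS ether of the cross-conjugated dienol of 17) | O=C(OCc1ccccc1)/C=C(\C)[C@H](O[Si](C)(C)C(C)(C)C)C[C@@H](O[Si](CC)(CC)CC)C(C)(C)[C@@H]1C=C(O[Si](C)(C)C)C=C1C
F6 | step 9 | tricyclic silyl enol ether (TMS enol ether of 21) | CC(C)(C)[Si](C)(C)O[C@@H]1C[C@@H](O[Si](CC)(CC)CC)C(C)(C)[C@@H]2[C@H]3C(O[Si](C)(C)C)=C[C@]2(C)[C@H](C(=O)OCc4ccccc4)[C@]31C
F7 | step 18 | phosphonopropionate ester (2-[bis(2,2,2-trifluoroethoxy)phosphoryl]propanoate on the C1 oxygen, both epimers at the phosphonate carbon) | CC(C(=O)O[C@@H]1C[C@@H](OC(=O)[C@@]2(C)O[C@@H]2C)C(C)(C)[C@@H]2[C@H]3C(=O)C=C(C)[C@@H]2[C@]31C)P(=O)(OCC(F)(F)F)OCC(F)(F)F
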